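## Analysis of the target

- The target 25 is an acylphloroglucinol: a 2,6-dihydroxy-4-methoxyphenyl ketone (ring A, the only ring) whose acyl group is an unbranched C18 chain, numbered here from the ketone carbon C1 to the methyl carbon C18.
- The chain carries four methylenes (C2–C5), a Z alkene C6=C7, the methylene C8, a secondary carbinol at C9, a conjugated 10E,12Z-diene, the doubly allylic methylene C14, a Z alkene C15=C16 and an ethyl end.
- C9 is the only stereocentre. With the order OH > C10 > C8 > H it is R, and because it stands alone it cannot be relayed from a neighbour; it has to be bought or set by a reagent.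
- The C9 hydroxyl is allylic to a diene and ionises easily in acid to a pentadienyl cation, which leads to transposition or dehydration.
- C14 and C8 are prone to hydrogen abstraction and to base-induced migration of double bonds into conjugation, and the three Z alkenes rule out hydrogenation and late radical-chain or iodine-mediated steps.
- Ring A is an electron-rich, oxidisable resorcinol, so the ketone cannot be installed by acid-mediated acylation once the polyene is present.
- The difficulty lies in keeping four alkene geometries and one allylic stereocentre intact while C1 and C10 sit at different oxidation states and ring A is protected and released under conditions the dienyl carbinol survives.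
- The route rests on the pattern O–C9(H)–C8H2 with C10 as an sp2 carbon. This is C2 of malic acid with its C1 carboxyl (future C10) and its C3 methylene (future C8), so the C4 carboxyl can be spent as a radical leaving group to join C8 to the preformed Z-alkene carbon C7.

## Retrosynthetic reasoning

**Unmasking.** Target 25 is taken back to 24, in which both phenols are 1-ethoxyethyl acetals and the C9 oxygen is a triethylsilyl ether. These groups are chosen because all three leave in one weakly acidic methanolysis, and because the acetal oxygens direct the metalation used in the next disconnection.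

**C1–aryl bond.** 24 is cut between the ketone carbon C1 and ring A, giving the N-methoxy-N-methylamide 20 as acyl donor and the aryllithium 23. Ring A is symmetric about the axis through C1' and C4', so the nucleophilic carbon is the one flanked by the two acetal oxygens of 22, which comes from the phenol 21. Cutting here avoids Friedel–Crafts acylation in the presence of the polyene and keeps the ring out of all earlier steps. Amide 20 is the methyl ester 19 at the same oxidation state.

**C12=C13.** 19 is cut at the Z alkene of the diene into the enal 14 and the non-stabilised ylide 18. The ylide comes from the salt 17, the iodide 16 and the alcohol 15, which already holds the C15=C16 Z alkene. A non-stabilised ylide on an enal gives the Z geometry kinetically, and the skipped triene, the most fragile part, appears only four steps from the end.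

**C10=C11.** 14 is cut at the E alkene into the α-silyloxy aldehyde 12 and the stabilised ylide 13. This adds C11 and C12 at the aldehyde oxidation state in one step, so no hydride has to be used while the C1 ester is present.

**Oxidation state of C10.** 12 comes from the bis-silyl ether 11 by oxidative removal of the primary silyl group, 11 from the diol 10, and 10 from the dioxolanone 8. The cut is placed here because the ring carbonyl of 8 is an activated, α-oxygenated lactone that a mild hydride reduces while the unactivated C1 methyl ester is left alone. This differentiates the two carboxyl carbons without extra protecting groups.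

**C7–C8 (key disconnection).** 8 is cut between the sp3 carbon C8 and the alkene carbon C7 into the redox-active ester 3 and the Z-iodoalkene 7. A cut at C8–C9 or C9–C10 would make the stereocentre the reacting carbon and would require reagent-controlled asymmetric addition. The C7–C8 cut puts the reactive site one atom away, so C9 is carried unchanged from the chiral pool. The forward reaction must form an sp3–sp2 bond from a primary radical with retention of the Z geometry.

**Coupling partners.** 3 is the activated ester of the acetonide acid 2, which comes from 1 by selective ketalisation of the α-hydroxy acid unit. 7 comes from the iodoalkyne 6 by syn delivery of two hydrogens, 6 from the terminal alkyne 5, and 5 from the acid 4.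

## Alternatives that were turned down

**Alternative 1: orthoester Claisen through a propargylic alcohol, cut at C10–C11.**
- Forward key step: racemic propargylic alcohol A1, (Z)-oct-5-en-1-yn-3-ol, would be heated with an orthoacetate and a trace of weak acid. The mixed ketene acetal rearranges [3,3] through the alkyne to the allenoate A2, ethyl (7Z)-deca-3,4,7-trienoate. A prototropic shift would then give the dienoate A3, ethyl (2E,4Z,7Z)-deca-2,4,7-trienoate, which is C9–C18 of 25 with C9 as the ester carbon.
- For it: the diene half is reached in two steps from cheap material, the sigmatropic step is dependable, and the configuration of A1 does not matter. On step count for the C9–C18 segment it is stronger than the two olefinations used here.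
- Against it: C9 arrives as an achiral carboxyl carbon, so the only stereocentre of 25 is not addressed. It would have to be created later on a trienyl substrate, either by asymmetric reduction of a ketone whose C8 methylene lies between the carbonyl and the C6=C7 alkene (prone to conjugation), or by an allyl-type addition that would have to react through its α carbon.
- The base-mediated shift from A2 to A3 passes through a delocalised anion next to the doubly allylic C14, so geometry and position of the alkenes can leak. A1 itself would come from a β,γ-unsaturated aldehyde that conjugates easily.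
- Comparison: the chosen route spends more steps on the diene but takes C9 from 1 with no asymmetric step on a sensitive intermediate.

**Alternative 2: lithiation–borylation, cut at C9–C10.**
- Forward key step: carbamate A4, 3-(tert-butyldimethylsilyloxy)propyl N,N-diisopropylcarbamate, would be deprotonated next to oxygen by a secondary alkyllithium bound to a chiral diamine. The carbanion would be trapped by the trienyl boronate A5, 2-[(1E,3Z,6Z)-nona-1,3,6-trien-1-yl]-4,4,5,5-tetramethyl-1,3,2-dioxaborolane. The ate complex would undergo 1,2-migration of the trienyl group with loss of carbamate, and alkaline peroxide work-up would give A6, (3R,4E,6Z,9Z)-1-(tert-butyldimethylsilyloxy)dodeca-4,6,9-trien-3-ol, which is C7–C18 of 25.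
- For it: C9–C10 is formed and C9 is set in one flask by reagent control, and the whole triene arrives in one piece. In convergence it is stronger than the chosen route.
- Against it: A5 needs its own multistep stereodefined synthesis. The intermediate α-dienyl boronic ester is an allylic boronate that can shift boron along the diene before oxidation, eroding position and configuration. A stoichiometric chiral diamine and cryogenic organolithium chemistry are required.
- After A6, C1–C6 would have to be attached by Z-olefination of a C7 aldehyde whose β-oxygen at C9 is dienylic, so elimination into a conjugated tetraene threatens under the basic ylide conditions.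
- Comparison: in the chosen route C7 is never a carbonyl, C9 comes from 1 without a chiral reagent, and the triene is built last.

**Alternative 3: enzymatic dioxygenation of the intact C18 acid.**
- Forward key step: stearidonic acid A7, (6Z,9Z,12Z,15Z)-octadeca-6,9,12,15-tetraenoic acid, holds all chain carbons. A 9R-selective lipoxygenase, a non-heme iron dioxygenase, would abstract hydrogen from C11 and deliver oxygen from air to C9 with shift of the 9Z alkene to 10E, giving the hydroperoxide A8, (6Z,9R,10E,12Z,15Z)-9-hydroperoxyoctadeca-6,10,12,15-tetraenoic acid.
- For it: one step forms the C9–O bond, the stereocentre and the E,Z-diene. After reduction of the hydroperoxide only the aryl ketone end game remains, so in step economy this is clearly the strongest of all four routes.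
- Against it: the substrate has three doubly allylic methylenes (C8, C11, C14), so positional fidelity depends entirely on the enzyme. Lipoxygenases with 9R selectivity are uncommon and not off-the-shelf reagents, and their behaviour on an 18:4 substrate with the extra 6Z alkene cannot be argued from structure. Regioisomeric hydroperoxides would be hard to separate.
- Comparison: the chosen route is much longer, but every bond is made by a reaction whose site and geometry follow from the reagents and not from an enzyme pocket.

Key step: step 6

Remark: the acetal carbons of the 1-ethoxyethyl groups in 22, 23 and 24 are uncontrolled stereocentres (diastereomer mixtures); this has no consequence because both groups are removed in step 17.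

## Route

Step 1
Reactants: 1 (R)-malic acid
Product: 2 2-[(4R)-2,2-dimethyl-5-oxo-1,3-dioxolan-4-yl]acetic acid
Conditions: 2,2-dimethoxypropane, pyridinium p-toluenesulfonate (cat.), rt
Reagents that add atoms: 2,2-dimethoxypropane, COC(C)(C)OC
Why: Acid-catalysed transketalisation closes the five-membered dioxolanone on the α-hydroxy acid unit in preference to the six-membered ring through the distal carboxyl, leaving that carboxyl free; the stereocentre is not involved.

Step 2
Reactants: 2 2-[(4R)-2,2-dimethyl-5-oxo-1,3-dioxolan-4-yl]acetic acid
Product: 3 1,3-dioxoisoindolin-2-yl 2-[(4R)-2,2-dimethyl-5-oxo-1,3-dioxolan-4-yl]acetate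
Conditions: N-hydroxyphthalimide, i-PrN=C=N-i-Pr, DMAP (cat.), CH2Cl2, 0 °C to rt
Reagents that add atoms: N-hydroxyphthalimide, ON1C(=O)c2ccccc2C1=O
Why: Carbodiimide (Steglich-type) esterification of the free acid with the N-hydroxy imide; the dioxolanone is not attacked by the weakly nucleophilic imide oxygen under these conditions.

Step 3
Reactants: 4 hept-6-ynoic acid
Product: 5 methyl hept-6-ynoate
Conditions: MeOH, H2SO4 (cat.), reflux
Reagents that add atoms: methanol, CO
Why: Fischer esterification; the terminal alkyne is inert to dilute acid in methanol.

Step 4
Reactants: 5 methyl hept-6-ynoate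
Product: 6 methyl 7-iodohept-6-ynoate
Conditions: N-iodosuccinimide, AgNO3 (cat.), acetone, rt, dark
Reagents that add atoms: N-iodosuccinimide, O=C1CCC(=O)N1I
Why: Silver-catalysed electrophilic iodination of a terminal alkyne through the silver acetylide; the ester is a spectator.

Step 5
Reactants: 6 methyl 7-iodohept-6-ynoate
Product: 7 methyl (Z)-7-iodohept-6-enoate
Conditions: 2-nitrobenzenesulfonyl hydrazide, Et3N, THF/i-PrOH, rt
Reagents that add atoms: none
Why: Diimide released from the sulfonyl hydrazide transfers two hydrogens to one face of the iodoalkyne in a concerted step, so iodine and the chain end up cis (Z); the C–I bond and the ester do not react with diimide, and over-reduction is limited by the amount of hydrazide.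

Step 6
Reactants: 3 1,3-dioxoisoindolin-2-yl 2-[(4R)-2,2-dimethyl-5-oxo-1,3-dioxolan-4-yl]acetate; 7 methyl (Z)-7-iodohept-6-enoate
Product: 8 methyl (6Z)-8-[(4R)-2,2-dimethyl-5-oxo-1,3-dioxolan-4-yl]oct-6-enoate
Conditions: NiCl2·6H2O (cat.), 2,2'-bipyridine (cat.), AgNO3 (0.3 equiv), LiCl, DMF, Mg anode, reticulated vitreous carbon cathode, constant current, undivided cell, rt; 3 in excess
Reagents that add atoms: none
Why: The cathode reduces the divalent nickel–bipyridine complex to low-valent nickel, which inserts into the C–I bond of 7 with retention of the Z geometry. One-electron transfer to ester 3 fragments it into phthalimide anion, carbon dioxide and a primary radical at C8, which the alkenylnickel species captures to give a trivalent alkyl(alkenyl)nickel complex; reductive elimination forms the C7–C8 bond while the Mg anode supplies the electrons. The closest known reaction type is the nickel-electrocatalytic decarboxylative alkenylation of redox-active alkyl esters with alkenyl iodides, and only the pairing of these two partners is new. No ring is closed and no stereocentre is formed: the radical sits on C8, next to but not at C9, so the R configuration of 1 is carried through. The step needs cross-coupling over homocoupling; this is secured because the two electrophiles are activated differently (two-electron insertion for the sp2 iodide, one-electron reduction for the ester) and because 3 is used in excess. It also needs retention of the Z alkene, which rests on stereospecific oxidative addition and fast reductive elimination at room temperature. The C8 radical is unconjugated and its β-oxygen is held in the acetal ring, so fragmentation and β-elimination are not expected, and silver deposited on the cathode from AgNO3 keeps the working potential low enough that the methyl ester and the dioxolanone are not reduced.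

Step 7
Reactants: 8 methyl (6Z)-8-[(4R)-2,2-dimethyl-5-oxo-1,3-dioxolan-4-yl]oct-6-enoate
Product: 10 methyl (6Z,9R)-9,10-dihydroxydec-6-enoate, via methyl (6Z,9R)-9-hydroxy-10-oxodec-6-enoate 9 (not isolated)
Conditions: NaBH4, THF/MeOH, 0 °C
Reagents that add atoms: none
Why: Chemoselective borohydride reduction: the ring carbonyl is an α-oxygenated lactone with an acetal oxygen as leaving group and accepts hydride (or methoxide, then hydride) at 0 °C, releasing acetone and the α-hydroxy aldehyde 9, which is reduced at once, whereas the unactivated C1 methyl ester is inert to NaBH4 at this temperature; C9 is untouched.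

Step 8
Reactants: 10 methyl (6Z,9R)-9,10-dihydroxydec-6-enoate
Product: 11 methyl (6Z,9R)-9,10-bis(triethylsilyloxy)dec-6-enoate
Conditions: Et3SiCl, imidazole, DMAP (cat.), CH2Cl2, 0 °C to rt
Reagents that add atoms: chlorotriethylsilane, CC[Si](Cl)(CC)CC
Why: Standard silylation of both hydroxyls; two identical groups are installed so that the next step can tell them apart by their steric environment alone.

Step 9
Reactants: 11 methyl (6Z,9R)-9,10-bis(triethylsilyloxy)dec-6-enoate
Product: 12 methyl (6Z,9R)-10-oxo-9-(triethylsilyloxy)dec-6-enoate
Conditions: (COCl)2, DMSO, CH2Cl2, −78 to −40 °C; then Et3N, −78 °C to rt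
Reagents that add atoms: none
Why: Selective Swern oxidation of a primary triethylsilyl ether: the chlorosulfonium reagent attacks the unhindered primary silyl ether oxygen, passes the silyl group to chloride and forms the alkoxysulfonium ion that collapses to the aldehyde with Et3N, while the secondary ether at C9 is too hindered to react at −40 °C; the short exposure to amine at low temperature should leave the α-silyloxy stereocentre intact.

Step 10
Reactants: 12 methyl (6Z,9R)-10-oxo-9-(triethylsilyloxy)dec-6-enoate; 13 2-(triphenylphosphoranylidene)acetaldehyde
Product: 14 methyl (6Z,9R,10E)-12-oxo-9-(triethylsilyloxy)dodeca-6,10-dienoate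
Conditions: toluene, 80 °C
Reagents that add atoms: none
Why: Wittig reaction of a stabilised ylide, which is reversible at the betaine/oxaphosphetane stage and gives the E enal; the α-oxygenated aldehyde 12 is more electrophilic than the product enal, which limits a second homologation, and the neutral conditions do not epimerise C9.

Step 11
Reactants: 15 (Z)-hex-3-en-1-ol
Product: 16 (Z)-1-iodohex-3-ene
Conditions: I2, PPh3, imidazole, CH2Cl2, 0 °C to rt
Reagents that add atoms: iodine, II
Why: Appel-type iodination of a primary alcohol through the alkoxyphosphonium ion with SN2 displacement by iodide; the remote Z alkene is not involved.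

Step 12
Reactants: 16 (Z)-1-iodohex-3-ene
Product: 17 [(3Z)-hex-3-en-1-yl]triphenylphosphonium iodide
Conditions: PPh3, MeCN, reflux
Reagents that add atoms: triphenylphosphine, c1ccc(cc1)P(c1ccccc1)c1ccccc1
Why: SN2 quaternisation of the phosphine by a primary iodide; the salt can be purified by crystallisation before the ylide is made.

Step 13
Reactants: 17 [(3Z)-hex-3-en-1-yl]triphenylphosphonium iodide; 14 methyl (6Z,9R,10E)-12-oxo-9-(triethylsilyloxy)dodeca-6,10-dienoate
Product: 19 methyl (6Z,9R,10E,12Z,15Z)-9-(triethylsilyloxy)octadeca-6,10,12,15-tetraenoate, via [(3Z)-hex-3-en-1-ylidene]triphenylphosphorane 18 (not isolated)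
Conditions: NaN(SiMe3)2, THF, −78 °C; then 14, −78 to 0 °C
Reagents that add atoms: none
Why: Z-selective Wittig reaction of a non-stabilised ylide under lithium-free conditions: kinetic, irreversible formation of the cis oxaphosphetane gives the 12Z alkene next to the existing 10E alkene; at −78 °C the ylide reacts with the aldehyde and not with the methyl ester, and a slight deficit of base avoids enolisation.

Step 14
Reactants: 19 methyl (6Z,9R,10E,12Z,15Z)-9-(triethylsilyloxy)octadeca-6,10,12,15-tetraenoate
Product: 20 (6Z,9R,10E,12Z,15Z)-N-methoxy-N-methyl-9-(triethylsilyloxy)octadeca-6,10,12,15-tetraenamide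
Conditions: MeNHOMe·HCl, i-PrMgCl, THF, −20 to 0 °C
Reagents that add atoms: N,O-dimethylhydroxylamine hydrochloride, CNOC.Cl
Why: Direct aminolysis of the methyl ester by the chloromagnesium amide formed in the flask (Weinreb amide synthesis); the magnesium amide is too weak a base to shift the skipped alkenes, and the silyl ether is stable to it.

Step 15
Reactants: 21 5-methoxyresorcinol
Product: 22 1,3-bis(1-ethoxyethoxy)-5-methoxybenzene
Conditions: ethyl vinyl ether, pyridinium p-toluenesulfonate (cat.), CH2Cl2, 0 °C to rt
Reagents that add atoms: ethyl vinyl ether, C=COCC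
Why: Acid-catalysed addition of both phenols to the enol ether gives the mixed acetals; with this weak acid O-addition should outrun alkylation of the electron-rich ring.

Step 16
Reactants: 22 1,3-bis(1-ethoxyethoxy)-5-methoxybenzene; 20 (6Z,9R,10E,12Z,15Z)-N-methoxy-N-methyl-9-(triethylsilyloxy)octadeca-6,10,12,15-tetraenamide
Product: 24 (6Z,9R,10E,12Z,15Z)-1-[2,6-bis(1-ethoxyethoxy)-4-methoxyphenyl]-9-(triethylsilyloxy)octadeca-6,10,12,15-tetraen-1-one, via [2,6-bis(1-ethoxyethoxy)-4-methoxyphenyl]lithium 23 (not isolated)
Conditions: n-BuLi, THF, 0 °C; then 20, −78 to 0 °C; aq. NH4Cl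
Reagents that add atoms: none
Why: Directed ortho-metalation places lithium on the ring carbon between the two acetal oxygens, which chelate better than the methoxy group, and the aryllithium adds once to the Weinreb amide because the chelated tetrahedral intermediate holds until work-up; the ketone forms without any acid, and the silyl ether and alkenes are inert to the aryl anion at low temperature.

Step 17
Reactants: 24 (6Z,9R,10E,12Z,15Z)-1-[2,6-bis(1-ethoxyethoxy)-4-methoxyphenyl]-9-(triethylsilyloxy)octadeca-6,10,12,15-tetraen-1-one
Product: 25 (6Z,9R,10E,12Z,15Z)-1-(2,6-dihydroxy-4-methoxyphenyl)-9-hydroxyoctadeca-6,10,12,15-tetraen-1-one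
Conditions: pyridinium p-toluenesulfonate (cat.), MeOH, 0 °C to rt
Reagents that add atoms: none
Why: Mild acid-catalysed methanolysis exchanges both aryl acetals (very labile, assisted by the ortho ketone) and the secondary triethylsilyl ether into volatile methyl acetal and methyl silyl ether; a pyridinium acid is weak enough that ionisation of the dienyl carbinol at C9 should not compete, so configuration and alkene geometries are kept.

## Compound list

1 | (R)-malic acid | O[C@H](CC(=O)O)C(=O)O | starting material
2 | 2-[(4R)-2,2-dimethyl-5-oxo-1,3-dioxolan-4-yl]acetic acid | O=C1OC(C)(C)O[C@@H]1CC(=O)O | intermediate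
3 | 1,3-dioxoisoindolin-2-yl 2-[(4R)-2,2-dimethyl-5-oxo-1,3-dioxolan-4-yl]acetate | O=C1OC(C)(C)O[C@@H]1CC(=O)ON1C(=O)c2ccccc2C1=O | intermediate
4 | hept-6-ynoic acid | C#CCCCCC(=O)O | starting material
5 | methyl hept-6-ynoate | C#CCCCCC(=O)OC | intermediate
6 | methyl 7-iodohept-6-ynoate | IC#CCCCCC(=O)OC | intermediate
7 | methyl (Z)-7-iodohept-6-enoate | COC(=O)CCCC/C=C\I | intermediate
8 | methyl (6Z)-8-[(4R)-2,2-dimethyl-5-oxo-1,3-dioxolan-4-yl]oct-6-enoate | COC(=O)CCCC/C=C\C[C@H]1OC(C)(C)OC1=O | intermediate
9 | methyl (6Z,9R)-9-hydroxy-10-oxodec-6-enoate | COC(=O)CCCC/C=C\C[C@@H](O)C=O | intermediate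
10 | methyl (6Z,9R)-9,10-dihydroxydec-6-enoate | COC(=O)CCCC/C=C\C[C@@H](O)CO | intermediate
11 | methyl (6Z,9R)-9,10-bis(triethylsilyloxy)dec-6-enoate | COC(=O)CCCC/C=C\C[C@@H](O[Si](CC)(CC)CC)CO[Si](CC)(CC)CC | intermediate
12 | methyl (6Z,9R)-10-oxo-9-(triethylsilyloxy)dec-6-enoate | COC(=O)CCCC/C=C\C[C@@H](O[Si](CC)(CC)CC)C=O | intermediate
13 | 2-(triphenylphosphoranylidene)acetaldehyde | O=CC=P(c1ccccc1)(c1ccccc1)c1ccccc1 | starting material
14 | methyl (6Z,9R,10E)-12-oxo-9-(triethylsilyloxy)dodeca-6,10-dienoate | COC(=O)CCCC/C=C\C[C@@H](O[Si](CC)(CC)CC)/C=C/C=O | intermediate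
15 | (Z)-hex-3-en-1-ol | CC/C=C\CCO | starting material
16 | (Z)-1-iodohex-3-ene | CC/C=C\CCI | intermediate
17 | [(3Z)-hex-3-en-1-yl]triphenylphosphonium iodide | CC/C=C\CC[P+](c1ccccc1)(c1ccccc1)c1ccccc1.[I-] | intermediate
18 | [(3Z)-hex-3-en-1-ylidene]triphenylphosphorane | CC/C=C\CC=P(c1ccccc1)(c1ccccc1)c1ccccc1 | intermediate
19 | methyl (6Z,9R,10E,12Z,15Z)-9-(triethylsilyloxy)octadeca-6,10,12,15-tetraenoate | CC/C=C\C/C=C\C=C\[C@H](O[Si](CC)(CC)CC)C/C=C\CCCCC(=O)OC | intermediate
20 | (6Z,9R,10E,12Z,15Z)-N-methoxy-N-methyl-9-(triethylsilyloxy)octadeca-6,10,12,15-tetraenamide | CC/C=C\C/C=C\C=C\[C@H](O[Si](CC)(CC)CC)C/C=C\CCCCC(=O)N(C)OC | intermediate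
21 | 5-methoxyresorcinol | COc1cc(O)cc(O)c1 | starting material
22 | 1,3-bis(1-ethoxyethoxy)-5-methoxybenzene | CCOC(C)Oc1cc(OC)cc(OC(C)OCC)c1 | intermediate
23 | [2,6-bis(1-ethoxyethoxy)-4-methoxyphenyl]lithium | [Li]c1c(OC(C)OCC)cc(OC)cc1OC(C)OCC | intermediate
24 | (6Z,9R,10E,12Z,15Z)-1-[2,6-bis(1-ethoxyethoxy)-4-methoxyphenyl]-9-(triethylsilyloxy)octadeca-6,10,12,15-tetraen-1-one | CC/C=C\C/C=C\C=C\[C@H](O[Si](CC)(CC)CC)C/C=C\CCCCC(=O)c1c(OC(C)OCC)cc(OC)cc1OC(C)OCC | intermediate
25 | (6Z,9R,10E,12Z,15Z)-1-(2,6-dihydroxy-4-methoxyphenyl)-9-hydroxyoctadeca-6,10,12,15-tetraen-1-one | CC/C=C\C/C=C\C=C\[C@H](O)C/C=C\CCCCC(=O)c1c(O)cc(OC)cc1O | target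

## Step count and least certain steps

Total step count: 17. Longest linear sequence: 12 steps (from 4 through steps 3, 4, 5, 6, 7, 8, 9, 10, 13, 14, 16 and 17).

**Step 6 (key step).**
- What may go wrong: radical generation and capture may be mismatched. The C8 radical can be reduced further or abstract hydrogen (protodecarboxylation) or dimerise before it meets the alkenylnickel species, and the alkenylnickel intermediate can homocouple or lose its Z geometry if reductive elimination is slow. Both partners are consumed at one electrode surface, so their rates are not set independently.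
- Fallback: it sets out from 1, returns at 10, and makes C6=C7 by olefination with C7 taken from the second carboxyl of malic acid. Compound 1 would be reduced with BH3·SMe2/B(OMe)3 to (R)-butane-1,2,4-triol F1. Its 1,2-diol would be closed with acetone and TsOH to 2-[(4R)-2,2-dimethyl-1,3-dioxolan-4-yl]ethanol F2, and Swern oxidation would give 2-[(4R)-2,2-dimethyl-1,3-dioxolan-4-yl]acetaldehyde F3. (6-Methoxy-6-oxohexyl)triphenylphosphonium bromide F4, from commercial methyl 6-bromohexanoate and PPh3, would be deprotonated with NaN(SiMe3)2 to methyl 6-(triphenylphosphoranylidene)hexanoate F5. F5 should react with F3 at −78 °C to give methyl (6Z)-8-[(4R)-2,2-dimethyl-1,3-dioxolan-4-yl]oct-6-enoate F6, and aqueous acetic acid would release the diol 10.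

**Step 16.**
- What may go wrong: deprotonation of 22 may not be confined to the carbon between the two acetal oxygens. The doubly ortho-substituted aryllithium 23 may also deprotonate C2 of 20 or cleave its N–O bond faster than it adds, because attack of a hindered aryl anion on a tertiary amide carbonyl is slow.
- Fallback: it sets out from 22 and 20 and returns at 24. Compound 22 would be lithiated and quenched with I2 to 1,3-bis(1-ethoxyethoxy)-2-iodo-5-methoxybenzene F8, which can be freed of any regioisomer before valuable material is committed. Amide 20 would be reduced with LiAlH4 at −78 °C to (6Z,9R,10E,12Z,15Z)-9-(triethylsilyloxy)octadeca-6,10,12,15-tetraenal F9. Iodine–lithium exchange on F8 with n-BuLi at −78 °C regenerates 23, which should add readily to the far more electrophilic aldehyde F9 to give (6Z,9R,10E,12Z,15Z)-1-[2,6-bis(1-ethoxyethoxy)-4-methoxyphenyl]-9-(triethylsilyloxy)octadeca-6,10,12,15-tetraen-1-ol F10 as a mixture of C1 epimers. Oxidation with Dess–Martin periodinane buffered with NaHCO3 would give 24.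

**Step 17.**
- What may go wrong: acid-promoted ionisation at C9 once the silyl group has left. The free dienyl carbinol can form a pentadienyl cation in methanol, leading to solvolysis, allylic transposition or dehydration.
- Fallback: it sets out from 24 and returns at 25, and separates the two deprotections so that the free carbinol never meets acid. A short, cold treatment of 24 with pyridinium p-toluenesulfonate in MeOH would remove only the far more labile aryl acetals and give (6Z,9R,10E,12Z,15Z)-1-(2,6-dihydroxy-4-methoxyphenyl)-9-(triethylsilyloxy)octadeca-6,10,12,15-tetraen-1-one F11. The silyl ether would then be cleaved by fluoride, Bu4NF buffered with AcOH in THF, to give 25.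

**Step 9.**
- What may go wrong: loss of discrimination between the primary and the secondary silyl ether, or epimerisation of the α-silyloxy aldehyde by Et3N during warming, since the two ethers differ only in steric access.
- Fallback: it sets out from 11 and returns at 12, and separates cleavage from oxidation. Brief treatment of 11 with pyridinium p-toluenesulfonate in MeOH/CH2Cl2 at 0 °C would remove the primary silyl group to give methyl (6Z,9R)-10-hydroxy-9-(triethylsilyloxy)dec-6-enoate F7. Oxidation with Dess–Martin periodinane and NaHCO3, which uses no amine base, would give 12.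

## Further compounds

F1 | step 6 | (R)-butane-1,2,4-triol | OCC[C@@H](O)CO
F2 | step 6 | 2-[(4R)-2,2-dimethyl-1,3-dioxolan-4-yl]ethanol | OCC[C@@H]1COC(C)(C)O1
F3 | step 6 | 2-[(4R)-2,2-dimethyl-1,3-dioxolan-4-yl]acetaldehyde | O=CC[C@@H]1COC(C)(C)O1
F4 | step 6 | (6-methoxy-6-oxohexyl)triphenylphosphonium bromide | COC(=O)CCCCC[P+](c1ccccc1)(c1ccccc1)c1ccccc1.[Br-]
F5 | step 6 | methyl 6-(triphenylphosphoranylidene)hexanoate | COC(=O)CCCCC=P(c1ccccc1)(c1ccccc1)c1ccccc1
F6 | step 6 | methyl (6Z)-8-[(4R)-2,2-dimethyl-1,3-dioxolan-4-yl]oct-6-enoate | COC(=O)CCCC/C=C\C[C@@H]1COC(C)(C)O1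
F7 | step 9 | methyl (6Z,9R)-10-hydroxy-9-(triethylsilyloxy)dec-6-enoate | COC(=O)CCCC/C=C\C[C@@H](O[Si](CC)(CC)CC)CO
F8 | step 16 | 1,3-bis(1-ethoxyethoxy)-2-iodo-5-methoxybenzene | CCOC(C)Oc1cc(OC)cc(OC(C)OCC)c1I
F9 | step 16 | (6Z,9R,10E,12Z,15Z)-9-(triethylsilyloxy)octadeca-6,10,12,15-tetraenal | CC/C=C\C/C=C\C=C\[C@H](O[Si](CC)(CC)CC)C/C=C\CCCCC=O
F10 | step 16 | (6Z,9R,10E,12Z,15Z)-1-[2,6-bis(1-ethoxyethoxy)-4-methoxyphenyl]-9-(triethylsilyloxy)octadeca-6,10,12,15-tetraen-1-ol | CC/C=C\C/C=C\C=C\[C@H](O[Si](CC)(CC)CC)C/C=C\CCCCC(O)c1c(OC(C)OCC)cc(OC)cc1OC(C)OCC
F11 | step 17 | (6Z,9R,10E,12Z,15Z)-1-(2,6-dihydroxy-4-methoxyphenyl)-9-(triethylsilyloxy)octadeca-6,10,12,15-tetraen-1-one | CC/C=C\C/C=C\C=C\[C@H](O[Si](CC)(CC)CC)C/C=C\CCCCC(=O)c1c(O)cc(OC)cc1O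
A1 | alternative 1 | (Z)-oct-5-en-1-yn-3-ol (racemic) | CC/C=C\CC(O)C#C
A2 | alternative 1 | ethyl (7Z)-deca-3,4,7-trienoate (racemic allene) | CC/C=C\CC=C=CCC(=O)OCC
A3 | alternative 1 | ethyl (2E,4Z,7Z)-deca-2,4,7-trienoate | CC/C=C\C/C=C\C=C\C(=O)OCC
A4 | alternative 2 | 3-(tert-butyldimethylsilyloxy)propyl N,N-diisopropylcarbamate | CC(C)N(C(C)C)C(=O)OCCCO[Si](C)(C)C(C)(C)C
A5 | alternative 2 | 2-[(1E,3Z,6Z)-nona-1,3,6-trien-1-yl]-4,4,5,5-tetramethyl-1,3,2-dioxaborolane | CC/C=C\C/C=C\C=C\B1OC(C)(C)C(C)(C)O1
A6 | alternative 2 | (3R,4E,6Z,9Z)-1-(tert-butyldimethylsilyloxy)dodeca-4,6,9-trien-3-ol | CC/C=C\C/C=C\C=C\[C@H](O)CCO[Si](C)(C)C(C)(C)C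
A7 | alternative 3 | stearidonic acid, (6Z,9Z,12Z,15Z)-octadeca-6,9,12,15-tetraenoic acid | CC/C=C\C/C=C\C/C=C\C/C=C\CCCCC(=O)O
A8 | alternative 3 | (6Z,9R,10E,12Z,15Z)-9-hydroperoxyoctadeca-6,10,12,15-tetraenoic acid | CC/C=C\C/C=C\C=C\[C@H](OO)C/C=C\CCCCC(=O)O
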